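**Plan**

- Cuts: C11=C13 is carried as a C11–CH2NMe2 group; the ten-membered carbocycle is opened at C4–C5 (alkenyl triflate plus aldehyde); the furanone at O–C3 and C1–C2 (C10 hydroxyl plus alkyne); the ester at O8; the core at C7–C8 and C11–C13. This leaves a C8 dithiane (C8–C9–C10–C1), the (S)-butenolide (C5–C6–C7–C11–C12) and an iminium salt.
- Forward: epoxide opening builds the dithiane; the three components are joined on the lactone ring, which is present from the start; C8 is reduced and acylated; an alkynol brings C2–C4 and C15 to C1; oxidation and oxa-Michael closure give the furanone ring; a Nozaki–Hiyama–Kishi reaction closes the ten-membered ring; quaternisation and elimination unmask the methylene.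
- Stereochemistry: C10 from (R)-2-methylglycidol; C6 from the butenolide; C7 by addition anti to the C6 substituent; C8 by reduction directed by the C10 hydroxyl; C5 by Felkin–Anh addition during ring closure.
- Enabling feature: C7 is the β-carbon of the γ-lactone ring O–C6–C7–C11–C12, trans to the C6 substituent and bonded to the oxygenated C8, and the enolate carbon C11 lacks only C13. An acyl-anion equivalent and a one-carbon electrophile can therefore be added across C7=C11 of a butenolide in one flask.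

Key step: step 5

Remark on the chemistry: germacrane numbering (C1–C15) is used for all intermediates; but-3-yn-2-ol is used as the racemate, because the carbinol centres it leaves at C1 and C4 are both oxidised in step 12.

**Route**

Step 1
Reactants: 1 (R)-2-methylglycidol
Product: 2 (S)-2-[(benzyloxy)methyl]-2-methyloxirane
Conditions: NaH, BnBr, Bu4NI (cat.), THF, 0 °C → rt
Reagents that add atoms: benzyl bromide, BrCc1ccccc1
Why: Williamson etherification of the primary alkoxide leaves the quaternary epoxide carbon (the future C10) untouched, and a degenerate Payne shift of the alkoxide would return the same enantiomer.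

Step 2
Reactants: 3 1,3-dithiane; 2 (S)-2-[(benzyloxy)methyl]-2-methyloxirane
Product: 5 (2S)-1-(benzyloxy)-3-(1,3-dithian-2-yl)-2-methylpropan-2-ol, via 2-lithio-1,3-dithiane 4 (not isolated)
Conditions: n-BuLi, THF, −30 °C; then 2, −30 → 0 °C; H2O
Reagents that add atoms: none
Why: Corey–Seebach alkylation, in which the dithianyl anion opens the 2,2-disubstituted epoxide by SN2 attack at its unsubstituted CH2 (C9), so that C8–C9 forms and the C10 carbinol keeps the configuration of 1.

Step 3
Reactants: 5 (2S)-1-(benzyloxy)-3-(1,3-dithian-2-yl)-2-methylpropan-2-ol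
Product: 6 {[(2S)-1-(benzyloxy)-3-(1,3-dithian-2-yl)-2-methylpropan-2-yl]oxy}trimethylsilane
Conditions: N-(trimethylsilyl)imidazole, CH2Cl2, rt
Reagents that add atoms: N-(trimethylsilyl)imidazole, C[Si](C)(C)n1ccnc1
Why: O-silylation by silyl transfer from the N-silylimidazole caps the hindered tertiary hydroxyl so that it cannot quench the dithianyl anion in step 5, and the labile group falls off again in step 6.

Step 4
Reactants: 7 (S)-5-(hydroxymethyl)furan-2(5H)-one
Product: 8 (S)-5-{[tert-butyl(diphenyl)silyl]oxymethyl}furan-2(5H)-one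
Conditions: TBDPSCl, imidazole, CH2Cl2, 0 °C → rt
Reagents that add atoms: tert-butyl(chloro)diphenylsilane, CC(C)(C)[Si](Cl)(c1ccccc1)c1ccccc1
Why: imidazole-mediated O-silylation of the primary alcohol gives a bulky, acid-stable ether that shields one face of the butenolide and should last until step 14.

Step 5
Reactants: 6 {[(2S)-1-(benzyloxy)-3-(1,3-dithian-2-yl)-2-methylpropan-2-yl]oxy}trimethylsilane; 8 (S)-5-{[tert-butyl(diphenyl)silyl]oxymethyl}furan-2(5H)-one; 9 N,N-dimethylmethyleneiminium iodide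
Product: 12 (3R,4S,5S)-4-{2-[(2S)-3-(benzyloxy)-2-methyl-2-(trimethylsilyloxy)propyl]-1,3-dithian-2-yl}-5-{[tert-butyl(diphenyl)silyl]oxymethyl}-3-[(dimethylamino)methyl]oxolan-2-one, via lithiated dithiane 10 (not isolated), via lithium enolate 11 (not isolated)
Conditions: t-BuLi, THF/HMPA (10:1), −78 °C; then 8, −78 °C; then 9, −78 → 0 °C; H2O
Reagents that add atoms: none
Why: t-BuLi removes the C8 proton of 6, the solvent-separated dithianyl anion 10 adds in Michael fashion to C7 of butenolide 8 instead of to the C12 carbonyl, and the lithium enolate 11 is alkylated at C11 by the iminium ion of 9 (Mannich reaction), so that C7–C8 and C11–C13 form in one flask. The closest known reaction type is the tandem conjugate addition of 2-lithio-1,3-dithianes to γ-substituted butenolides with electrophilic trapping of the enolate. No ring closes. C7 is set by approach of the anion anti to the silyloxymethyl group on C6, and C11 by approach of the iminium ion anti to the new dithianyl group on C7, giving the trans,trans lactone; C11 becomes trigonal in step 17, so only C7 has to last. The step needs 1,4- over 1,2-addition and must outrun removal of the C6 proton; HMPA, the soft sulfur-stabilised carbanion and the low temperature should secure both. A silyl shift from oxygen to carbon in 10 is not expected, because the Brook equilibrium lies on the side of the silyl ether and the stabilised carbanion.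

Step 6
Reactants: 12 (the trans,trans dithianyl lactone of step 5)
Product: 13 (3R,4S,5S)-4-[(3S)-4-(benzyloxy)-3-hydroxy-3-methylbutanoyl]-5-{[tert-butyl(diphenyl)silyl]oxymethyl}-3-[(dimethylamino)methyl]oxolan-2-one
Conditions: CF3CO2H, then PhI(OCOCF3)2, MeCN/H2O (9:1), 0 °C; cold NaHCO3 work-up
Reagents that add atoms: water, O
Why: oxidative dithioacetal hydrolysis by the hypervalent iodine reagent unveils the C8 ketone while the amine is masked as its trifluoroacetate salt and the aqueous acid cleaves the tertiary trimethylsilyl ether; the β-acyloxy ketone is used at once to forestall E1cB opening of the lactone.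

Step 7
Reactants: 13 (the C8 ketone with free C10 hydroxyl)
Product: 15 (3R,4R,5S)-4-[(1R,3S)-4-(benzyloxy)-1,3-dihydroxy-3-methylbutyl]-5-{[tert-butyl(diphenyl)silyl]oxymethyl}-3-[(dimethylamino)methyl]oxolan-2-one, via diethylboron chelate 14 (not isolated)
Conditions: Et2BOMe, THF/MeOH (4:1), −78 °C; then NaBH4, −78 °C; MeOH, evaporation
Reagents that add atoms: none
Why: Narasaka–Prasad reduction, in which the six-membered boron chelate between the C10 oxygen and the C8 carbonyl should keep the larger benzyloxymethyl arm equatorial and take hydride axially on the face that carries the C10 methyl, giving the 1,3-syn relation of O8 and O10 along the C7–C1 chain, that is (8R).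

Step 8
Reactants: 15 (the 8,10-syn diol)
Product: 16 (3R,4R,5S)-4-[(1R,3S)-4-(benzyloxy)-3-hydroxy-3-methyl-1-(3-methylbutanoyloxy)butyl]-5-{[tert-butyl(diphenyl)silyl]oxymethyl}-3-[(dimethylamino)methyl]oxolan-2-one
Conditions: (i-PrCH2CO)2O, Et3N, DMAP (cat.), CH2Cl2, 0 °C → rt
Reagents that add atoms: 3-methylbutanoic anhydride, CC(C)CC(=O)OC(=O)CC(C)C
Why: DMAP-catalysed acyl transfer esterifies the secondary C8 hydroxyl, while the tertiary C10 hydroxyl should stay free under these conditions.

Step 9
Reactants: 16 (the C8 isovalerate, C1 benzyl ether)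
Product: 17 (3R,4R,5S)-5-{[tert-butyl(diphenyl)silyl]oxymethyl}-4-[(1R,3S)-3,4-dihydroxy-3-methyl-1-(3-methylbutanoyloxy)butyl]-3-[(dimethylamino)methyl]oxolan-2-one
Conditions: H2 (1 atm), Pd(OH)2 on carbon, EtOAc/AcOH, rt
Reagents that add atoms: none
Why: hydrogenolysis of the benzyl ether is clean at this stage because no alkene and no sulfur is left in the molecule, and the acetic acid keeps the amine from slowing the catalyst.

Step 10
Reactants: 17 (the C1,C10 diol)
Product: 18 (3R,4R,5S)-5-{[tert-butyl(diphenyl)silyl]oxymethyl}-3-[(dimethylamino)methyl]-4-[(1R,3S)-3-hydroxy-3-methyl-1-(3-methylbutanoyloxy)-4-oxobutyl]oxolan-2-one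
Conditions: IBX, CF3CO2H, DMSO, rt
Reagents that add atoms: none
Why: oxidation with 2-iodoxybenzoic acid (IBX) converts the primary C1 alcohol of the 1,2-diol into the aldehyde without glycol cleavage; the tertiary C10 hydroxyl cannot be oxidised and the amine is protected as its salt.

Step 11
Reactants: 18 (the C1 aldehyde); 19 but-3-yn-2-ol (racemic)
Product: 21 (3R,4R,5S)-5-{[tert-butyl(diphenyl)silyl]oxymethyl}-3-[(dimethylamino)methyl]-4-[(1R,3S)-3,4,7-trihydroxy-3-methyl-1-(3-methylbutanoyloxy)oct-5-yn-1-yl]oxolan-2-one (mixture of epimers at the two new carbinol carbons C1 and C4), via dilithiated but-3-yn-2-ol 20 (not isolated)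
Conditions: 19, n-BuLi, THF, −78 → −20 °C; then 18, −78 → −40 °C; H2O
Reagents that add atoms: none
Why: 1,2-addition of the lithium acetylide to the non-enolisable aldehyde forms C1–C2 and brings in C2, C3, C4 and C15; one equivalent of reagent is spent on the C10 hydroxyl, and the lactone and ester should not react at this temperature.

Step 12
Reactants: 21 (the alkynyl triol)
Product: 23 (3R,4R,5S)-4-{(1R)-2-[(2S)-5-acetyl-2-methyl-3-oxo-2,3-dihydrofuran-2-yl]-1-(3-methylbutanoyloxy)ethyl}-5-{[tert-butyl(diphenyl)silyl]oxymethyl}-3-[(dimethylamino)methyl]oxolan-2-one, via hydroxy ynedione 22 (not isolated)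
Conditions: IBX, CF3CO2H, DMSO, rt; NaHCO3 work-up; then Et3N (cat.), CH2Cl2, rt
Reagents that add atoms: none
Why: IBX oxidation of both propargylic carbinols gives the ynedione, whose C3 is β to the C1 ketone, and base-catalysed 5-endo-dig oxa-Michael addition of the C10 hydroxyl to C3 (cycloisomerisation of a γ-hydroxy ynone) closes the 3(2H)-furanone with C4 as an acetyl carbon.

Step 13
Reactants: 23 (the 5-acetylfuranone)
Product: 25 enol triflate: 23 with the acetyl group turned into a 1-(trifluoromethanesulfonyloxy)ethenyl group on C3 (C4(OTf)=C15H2), via potassium dienolate 24 (not isolated)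
Conditions: KN(SiMe3)2, THF, −78 °C; then PhNTf2, −78 → 0 °C
Reagents that add atoms: N-phenylbis(trifluoromethanesulfonimide), O=S(=O)(N(c1ccccc1)S(=O)(=O)C(F)(F)F)C(F)(F)F
Why: kinetic enolisation followed by O-sulfonylation (enol triflate formation) should occur at the acetyl methyl, whose cross-conjugated dienolate makes it far more acidic than the lactone or ester α-positions.

Step 14
Reactants: 25 (the enol triflate, C5 silyl ether)
Product: 26 primary alcohol: 25 with the C5 silyl ether cleaved to CH2OH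
Conditions: HF·pyridine, pyridine, THF, 0 °C → rt
Reagents that add atoms: none
Why: fluoride-mediated desilylation under non-basic conditions frees the C5 hydroxyl without touching the alkenyl triflate, the ester or the lactone.

Step 15
Reactants: 26 (the C5 alcohol)
Product: 27 aldehyde: 26 with C5 oxidised to CHO on C6 of the lactone
Conditions: Dess–Martin periodinane, pyridine, CH2Cl2, 0 °C
Reagents that add atoms: none
Why: buffered Dess–Martin oxidation gives the α-acyloxy aldehyde under conditions mild enough to avoid epimerisation at C6, and the aldehyde is used directly.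

Step 16
Reactants: 27 (the C5 aldehyde bearing the C4 alkenyl triflate)
Product: 29 (5R,6S,7R,8R,10S,11R)-13-(dimethylamino)-11,13-dihydro derivative of the target (target with C11 as CH–CH2NMe2), via alkenylchromium dichloride 28 (not isolated)
Conditions: CrCl2, NiCl2 (cat.), DMSO/THF, rt, slow addition at high dilution; H2O
Reagents that add atoms: none
Why: Nozaki–Hiyama–Kishi reaction, in which zerovalent nickel inserts into the alkenyl triflate, transmetalation gives the alkenyl species of trivalent chromium, and its addition to the C5 aldehyde forms C4–C5 and closes the ten-membered carbocycle (a nine-membered ring counted through the furanone oxygen); attack anti to the C6–O bond (Felkin–Anh) should give the 5,6-anti carbinol, (5R).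

Step 17
Reactants: 29 (the macrocyclic Mannich base)
Product: 31 CNP0409337.1, (5R,6S,7R,8R,10S)-5-hydroxy-8-(3-methylbutanoyloxy)-1-oxo-3,10-epoxygermacra-2,4(15),11(13)-trien-12,6-olide, via trimethylammonium iodide 30 (not isolated)
Conditions: MeI, MeOH/THF, rt; then NaHCO3 (aq), rt
Reagents that add atoms: none
Why: N-methylation followed by mild-base E1cB (Hofmann-type) elimination of trimethylamine from the β-ammonio lactone unveils the C11=C13 methylene last, so that no earlier step has to tolerate this Michael acceptor.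

**Compound list**

1 | (R)-2-methylglycidol | C[C@@]1(CO)CO1 | starting material
2 | (S)-2-[(benzyloxy)methyl]-2-methyloxirane | C[C@@]1(COCc2ccccc2)CO1 | intermediate
3 | 1,3-dithiane | C1CSCSC1 | starting material
4 | 2-lithio-1,3-dithiane | [Li]C1SCCCS1 | intermediate
5 | (2S)-1-(benzyloxy)-3-(1,3-dithian-2-yl)-2-methylpropan-2-ol | C1CSC(C[C@@](O)(C)COCc2ccccc2)SC1 | intermediate
6 | {[(2S)-1-(benzyloxy)-3-(1,3-dithian-2-yl)-2-methylpropan-2-yl]oxy}trimethylsilane | C1CSC(C[C@@](O[Si](C)(C)C)(C)COCc2ccccc2)SC1 | intermediate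
7 | (S)-5-(hydroxymethyl)furan-2(5H)-one | OC[C@H]1OC(=O)C=C1 | starting material
8 | (S)-5-{[tert-butyl(diphenyl)silyl]oxymethyl}furan-2(5H)-one | O=C1C=C[C@@H](CO[Si](c2ccccc2)(c3ccccc3)C(C)(C)C)O1 | intermediate
9 | N,N-dimethylmethyleneiminium iodide | C=[N+](C)C.[I-] | starting material
10 | 2-lithio derivative of 6 | [Li]C1(C[C@@](O[Si](C)(C)C)(C)COCc2ccccc2)SCCCS1 | intermediate
11 | lithium lactone enolate after addition at C7 | [Li]OC1=C[C@@H]([C@@H](CO[Si](c2ccccc2)(c3ccccc3)C(C)(C)C)O1)C4(C[C@@](O[Si](C)(C)C)(C)COCc5ccccc5)SCCCS4 | intermediate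
12 | (3R,4S,5S)-4-{2-[(2S)-3-(benzyloxy)-2-methyl-2-(trimethylsilyloxy)propyl]-1,3-dithian-2-yl}-5-{[tert-butyl(diphenyl)silyl]oxymethyl}-3-[(dimethylamino)methyl]oxolan-2-one | CN(C)C[C@@H]1C(=O)O[C@H](CO[Si](c2ccccc2)(c3ccccc3)C(C)(C)C)[C@H]1C4(C[C@@](O[Si](C)(C)C)(C)COCc5ccccc5)SCCCS4 | intermediate
13 | (3R,4S,5S)-4-[(3S)-4-(benzyloxy)-3-hydroxy-3-methylbutanoyl]-5-{[tert-butyl(diphenyl)silyl]oxymethyl}-3-[(dimethylamino)methyl]oxolan-2-one | CN(C)C[C@@H]1C(=O)O[C@H](CO[Si](c2ccccc2)(c3ccccc3)C(C)(C)C)[C@H]1C(=O)C[C@@](O)(C)COCc4ccccc4 | intermediate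
14 | O10-diethylboryl chelate of 13 | CN(C)C[C@@H]1C(=O)O[C@H](CO[Si](c2ccccc2)(c3ccccc3)C(C)(C)C)[C@H]1C(=O)C[C@@](OB(CC)CC)(C)COCc4ccccc4 | intermediate
15 | (3R,4R,5S)-4-[(1R,3S)-4-(benzyloxy)-1,3-dihydroxy-3-methylbutyl]-5-{[tert-butyl(diphenyl)silyl]oxymethyl}-3-[(dimethylamino)methyl]oxolan-2-one | CN(C)C[C@@H]1C(=O)O[C@H](CO[Si](c2ccccc2)(c3ccccc3)C(C)(C)C)[C@H]1[C@H](O)C[C@@](O)(C)COCc4ccccc4 | intermediate
16 | (3R,4R,5S)-4-[(1R,3S)-4-(benzyloxy)-3-hydroxy-3-methyl-1-(3-methylbutanoyloxy)butyl]-5-{[tert-butyl(diphenyl)silyl]oxymethyl}-3-[(dimethylamino)methyl]oxolan-2-one | CN(C)C[C@@H]1C(=O)O[C@H](CO[Si](c2ccccc2)(c3ccccc3)C(C)(C)C)[C@H]1[C@H](OC(=O)CC(C)C)C[C@@](O)(C)COCc4ccccc4 | intermediate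
17 | (3R,4R,5S)-5-{[tert-butyl(diphenyl)silyl]oxymethyl}-4-[(1R,3S)-3,4-dihydroxy-3-methyl-1-(3-methylbutanoyloxy)butyl]-3-[(dimethylamino)methyl]oxolan-2-one | CN(C)C[C@@H]1C(=O)O[C@H](CO[Si](c2ccccc2)(c3ccccc3)C(C)(C)C)[C@H]1[C@H](OC(=O)CC(C)C)C[C@@](O)(C)CO | intermediate
18 | (3R,4R,5S)-5-{[tert-butyl(diphenyl)silyl]oxymethyl}-3-[(dimethylamino)methyl]-4-[(1R,3S)-3-hydroxy-3-methyl-1-(3-methylbutanoyloxy)-4-oxobutyl]oxolan-2-one | CN(C)C[C@@H]1C(=O)O[C@H](CO[Si](c2ccccc2)(c3ccccc3)C(C)(C)C)[C@H]1[C@H](OC(=O)CC(C)C)C[C@@](O)(C)C=O | intermediate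
19 | but-3-yn-2-ol (racemic) | CC(O)C#C | starting material
20 | dilithiated but-3-yn-2-ol | CC(O[Li])C#C[Li] | intermediate
21 | alkynyl triol, (1R,3S)-3,4,7-trihydroxy-3-methyl-1-(3-methylbutanoyloxy)oct-5-yn-1-yl side chain on C4 of the lactone (epimers at C1 and C4 of the germacrane numbering) | CN(C)C[C@@H]1C(=O)O[C@H](CO[Si](c2ccccc2)(c3ccccc3)C(C)(C)C)[C@H]1[C@H](OC(=O)CC(C)C)C[C@@](O)(C)C(O)C#CC(C)O | intermediate
22 | hydroxy ynedione, 4,7-dioxooct-5-ynyl analogue of 21 | CN(C)C[C@@H]1C(=O)O[C@H](CO[Si](c2ccccc2)(c3ccccc3)C(C)(C)C)[C@H]1[C@H](OC(=O)CC(C)C)C[C@@](O)(C)C(=O)C#CC(C)=O | intermediate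
23 | (3R,4R,5S)-4-{(1R)-2-[(2S)-5-acetyl-2-methyl-3-oxo-2,3-dihydrofuran-2-yl]-1-(3-methylbutanoyloxy)ethyl}-5-{[tert-butyl(diphenyl)silyl]oxymethyl}-3-[(dimethylamino)methyl]oxolan-2-one | CN(C)C[C@@H]1C(=O)O[C@H](CO[Si](c2ccccc2)(c3ccccc3)C(C)(C)C)[C@H]1[C@H](OC(=O)CC(C)C)C[C@]4(C)OC(=CC4=O)C(C)=O | intermediate
24 | potassium dienolate of 23 (O-potassio enolate of the acetyl group) | CN(C)C[C@@H]1C(=O)O[C@H](CO[Si](c2ccccc2)(c3ccccc3)C(C)(C)C)[C@H]1[C@H](OC(=O)CC(C)C)C[C@]4(C)OC(=CC4=O)C(=C)O[K] | intermediate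
25 | enol triflate of 23, 1-(trifluoromethanesulfonyloxy)ethenyl group on the furanone | CN(C)C[C@@H]1C(=O)O[C@H](CO[Si](c2ccccc2)(c3ccccc3)C(C)(C)C)[C@H]1[C@H](OC(=O)CC(C)C)C[C@]4(C)OC(=CC4=O)C(=C)OS(=O)(=O)C(F)(F)F | intermediate
26 | C5 primary alcohol (desilylated 25) | CN(C)C[C@@H]1C(=O)O[C@H](CO)[C@H]1[C@H](OC(=O)CC(C)C)C[C@]2(C)OC(=CC2=O)C(=C)OS(=O)(=O)C(F)(F)F | intermediate
27 | C5 aldehyde (oxidised 26) | CN(C)C[C@@H]1C(=O)O[C@H](C=O)[C@H]1[C@H](OC(=O)CC(C)C)C[C@]2(C)OC(=CC2=O)C(=C)OS(=O)(=O)C(F)(F)F | intermediate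
28 | C4 alkenylchromium dichloride derived from 27 | CN(C)C[C@@H]1C(=O)O[C@H](C=O)[C@H]1[C@H](OC(=O)CC(C)C)C[C@]2(C)OC(=CC2=O)C(=C)[Cr](Cl)Cl | intermediate
29 | (5R,6S,7R,8R,10S,11R)-13-(dimethylamino)-11,13-dihydro derivative of the target | CN(C)C[C@@H]1C(=O)O[C@H]2[C@H]1[C@H](OC(=O)CC(C)C)C[C@]1(C)OC(=CC1=O)C(=C)[C@H]2O | intermediate
30 | N-methyl quaternary ammonium iodide of 29 | C[N+](C)(C)C[C@@H]1C(=O)O[C@H]2[C@H]1[C@H](OC(=O)CC(C)C)C[C@]1(C)OC(=CC1=O)C(=C)[C@H]2O.[I-] | intermediate
31 | CNP0409337.1, (5R,6S,7R,8R,10S)-5-hydroxy-8-(3-methylbutanoyloxy)-1-oxo-3,10-epoxygermacra-2,4(15),11(13)-trien-12,6-olide | C=C1C(=O)O[C@H]2[C@H]1[C@H](OC(=O)CC(C)C)C[C@]1(C)OC(=CC1=O)C(=C)[C@H]2O | target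

**Step count**

Total: 17 steps. Longest linear sequence: 16 steps (from 1 through steps 1–3 and 5–17); step 4 is the one-step side branch.

**Steps most likely to fail**

1. Step 5. The hindered and strongly basic anion 10 may add to the C12 carbonyl, or remove the C6 proton of 8, instead of adding to C7. Fallback, setting out from 2 and rejoining at 13: bis(phenylsulfanyl)methane is deprotonated (n-BuLi, THF, 0 °C) to bis(phenylsulfanyl)methyllithium F1, which opens epoxide 2 to (2S)-1-(benzyloxy)-2-methyl-4,4-bis(phenylsulfanyl)butan-2-ol F2. Silylation as in step 3 gives its trimethylsilyl ether F3. The lithio derivative F4 (n-BuLi, TMEDA, THF, −78 °C) is a softer, less basic acyclic thioacetal anion of the kind that adds 1,4 to butenolides without a polar cosolvent. It is added to 8 to give lithium enolate F5, which 9 traps as the bis(phenylsulfanyl) analogue F6 of 12. The hydrolysis conditions of step 6 then lead back to 13.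

2. Step 7. Facial discrimination in the boron chelate may be poor, because the methyl and benzyloxymethyl groups on C10 differ little in size. Fallback, setting out from 13 and rejoining at 16: internal hydride delivery with Me4NBH(OAc)3 (MeCN/AcOH, −30 °C; Evans–Saksena reduction) places the smaller methyl axial in the chair transition state and is expected to favour the (8S)-diol F7. Mitsunobu esterification of F7 with 3-methylbutanoic acid (PPh3, DIAD, toluene, 0 °C) inverts C8 and gives 16 directly. Either C8 epimer can thus be taken to 16, one by acylation with retention and the other by esterification with inversion.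

3. Step 16. The strained transition state for closing the oxa-bridged ring may override the open-chain Felkin–Anh preference, so that the alkenylchromium adds to the other face of the aldehyde; slow closure would also favour intermolecular coupling. Fallback, setting out from 27 and rejoining at 29: the closure is run as in step 16 and the (5S)-carbinol F8, the C5 epimer of 29, is oxidised with Dess–Martin periodinane to the ring C5 ketone F9, an α-methylene ketone. Luche reduction (NaBH4, CeCl3·7H2O, MeOH, −78 °C) then sets C5 by hydride delivery from the outer face of the closed ring, so that the configuration is decided by an external reagent and no longer by the ring-closing event.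

**Further compounds**

F1 | step 5 | bis(phenylsulfanyl)methyllithium | [Li]C(Sc1ccccc1)Sc1ccccc1
F2 | step 5 | (2S)-1-(benzyloxy)-2-methyl-4,4-bis(phenylsulfanyl)butan-2-ol | c1ccc(cc1)SC(Sc2ccccc2)C[C@@](O)(C)COCc3ccccc3
F3 | step 5 | trimethylsilyl ether of F2 | c1ccc(cc1)SC(Sc2ccccc2)C[C@@](O[Si](C)(C)C)(C)COCc3ccccc3
F4 | step 5 | lithio derivative of F3 | [Li]C(Sc1ccccc1)(Sc2ccccc2)C[C@@](O[Si](C)(C)C)(C)COCc3ccccc3
F5 | step 5 | lithium lactone enolate from F4 and 8 | [Li]OC1=C[C@@H]([C@@H](CO[Si](c2ccccc2)(c3ccccc3)C(C)(C)C)O1)C(Sc4ccccc4)(Sc5ccccc5)C[C@@](O[Si](C)(C)C)(C)COCc6ccccc6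
F6 | step 5 | bis(phenylsulfanyl) analogue of 12 | CN(C)C[C@@H]1C(=O)O[C@H](CO[Si](c2ccccc2)(c3ccccc3)C(C)(C)C)[C@H]1C(Sc4ccccc4)(Sc5ccccc5)C[C@@](O[Si](C)(C)C)(C)COCc6ccccc6
F7 | step 7 | (8S)-diol, C8 epimer of 15 | CN(C)C[C@@H]1C(=O)O[C@H](CO[Si](c2ccccc2)(c3ccccc3)C(C)(C)C)[C@H]1[C@@H](O)C[C@@](O)(C)COCc4ccccc4
F8 | step 16 | (5S)-carbinol, C5 epimer of 29 | CN(C)C[C@@H]1C(=O)O[C@H]2[C@H]1[C@H](OC(=O)CC(C)C)C[C@]1(C)OC(=CC1=O)C(=C)[C@@H]2O
F9 | step 16 | C5 ketone of the macrocycle | CN(C)C[C@@H]1C(=O)O[C@H]2[C@H]1[C@H](OC(=O)CC(C)C)C[C@]1(C)OC(=CC1=O)C(=C)C2=O
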